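Numbering the oxolane O1, C2 (4-hydroxyphenyl), C3 (aroyl), C4 (4-hydroxybenzyl), C5 (2,4-dihydroxyphenyl), the route cuts C4–C5 and C2–C3. The feature exploited is the C3 carbonyl group lying between the cis C2/C5 aryl groups and beside the crowded cis C4/C5 pair. This is the fingerprint of an acetal-initiated Prins–pinacol (2-oxonia-Cope/aldol) cascade on a Z-alkene. In one operation SnCl4 converts a cis-4-aryl-5-(Z-alkenyl)-1,3-dioxolane, the 2,4-bis(benzyloxy)benzylidene acetal of an anti allylic diol, into the 3-formyl oxolane: two C–C bonds, the ring and four stereocentres. Aryllithium addition, oxidation and hydrogenolysis complete the target.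

Key step: step 6

Remark (precursor design): the allylic diol is used as its anti (1R,2S) isomer, because in the reacting chair its stannyloxy group is then equatorial and only the carbinol hydrogen faces the axial Z-substituent, whereas the syn isomer would place that oxygen 1,3-diaxial to the Z-substituent and set the two carbinol centres against each other.
Remark (acetal carbon): every dioxolane in the route is carried as a mixture of epimers at the acetal carbon, which becomes planar on ionisation, so the SMILES leave this centre open.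
Remark (supply): 1-(benzyloxy)-4-(2-bromoethyl)benzene and allenylboronic acid pinacol ester are taken as catalogue compounds.

Step 1
Reactants: 1 4-(benzyloxy)benzaldehyde; 2 allenylboronic acid pinacol ester
Product: 5 (1R,2S)-1-[4-(benzyloxy)phenyl]but-3-ene-1,2-diol (anti), via E-borylallylborane 3 (not isolated), via borinate adduct 4 (not isolated)
Conditions: (+)-α-pinene, BH3·SMe2, THF, 0 °C [gives (−)-Ipc2BH]; 2, THF, 0 °C; 1, −78 °C; 3 M NaOH, 30% H2O2, 0 °C → rt
Reagents that add atoms: hydrogen peroxide, OO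
Why: Brown-type allylboration, in which allene hydroboration gives the E-γ-borylallylborane 3, whose Zimmerman–Traxler chair adds to the Si face of 1 (dictated by the isopinocampheyl groups from (+)-α-pinene) to set 1R and the anti relation, and oxidation of the C–B bond with retention delivers the 2S carbinol.

Step 2
Reactants: 5 (1R,2S)-1-[4-(benzyloxy)phenyl]but-3-ene-1,2-diol; 6 2,4-bis(benzyloxy)benzaldehyde
Product: 8 (4R,5S)-4-[4-(benzyloxy)phenyl]-2-[2,4-bis(benzyloxy)phenyl]-5-ethenyl-1,3-dioxolane (4,5-cis), via dimethyl acetal 7 (not isolated)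
Conditions: 6, HC(OMe)3, PPTS (cat), MeOH, 40 °C; evaporate; 5, PPTS (cat), PhMe, 35 °C, reduced pressure (removal of MeOH)
Reagents that add atoms: none
Why: Acid-catalysed transacetalisation, in which the strongly stabilised 2,4-dialkoxybenzylic oxocarbenium ion exchanges methanol for the diol under an acid too weak to ionise the benzylic C–O bond of 5, so both carbinol centres are kept.

Step 3
Reactants: 8 (4R,5S)-4-aryl-5-ethenyl dioxolane
Product: 10 (4R,5R)-5-[4-(benzyloxy)phenyl]-2-[2,4-bis(benzyloxy)phenyl]-1,3-dioxolane-4-carbaldehyde (4,5-cis), via vicinal diol 9 (not isolated)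
Conditions: OsO4 (cat), NaIO4, 2,6-lutidine, dioxane–H2O, rt; used crude
Reagents that add atoms: osmium tetroxide, O=[Os](=O)(=O)=O (oxygen carrier); sodium periodate, [Na+].[O-]I(=O)(=O)=O (stoichiometric oxygen source)
Why: Lemieux–Johnson cleavage, in which osmylation of the only alkene and periodate scission of diol 9 give the aldehyde while 2,6-lutidine keeps the medium neutral, so the acetal and the α-centre stay untouched.

Step 4
Reactants: 11 1-(benzyloxy)-4-(2-bromoethyl)benzene
Product: 12 {2-[4-(benzyloxy)phenyl]ethyl}triphenylphosphonium bromide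
Conditions: PPh3, MeCN, reflux
Reagents that add atoms: triphenylphosphine, c1ccccc1P(c1ccccc1)c1ccccc1
Why: SN2 quaternisation of triphenylphosphine by a primary alkyl bromide.

Step 5
Reactants: 10 cis-dioxolane-4-carbaldehyde; 12 phosphonium bromide
Product: 14 (4R,5S)-4-[4-(benzyloxy)phenyl]-5-{(1Z)-3-[4-(benzyloxy)phenyl]prop-1-enyl}-2-[2,4-bis(benzyloxy)phenyl]-1,3-dioxolane (4,5-cis), via phosphorus ylide 13 (not isolated)
Conditions: 12, NaHMDS, THF, −78 → 0 °C; 10, −78 °C → rt
Reagents that add atoms: none
Why: Z-selective Wittig olefination, in which the non-stabilised ylide made lithium-free with a sodium base adds under kinetic control through the cis-oxaphosphetane, while the low temperature and the absence of excess base protect the epimerisable aldehyde centre.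

Step 6
Reactants: 14 cis-4-aryl-5-(Z-alkenyl) dioxolane
Product: 18 (2S,3S,4S,5R)-4-[4-(benzyloxy)benzyl]-2-[4-(benzyloxy)phenyl]-5-[2,4-bis(benzyloxy)phenyl]oxolane-3-carbaldehyde, via ring-opened oxocarbenium ion 15 (not isolated), via oxonia-Cope enolate 16 (not isolated), via all-cis aldehyde 17 (not isolated)
Conditions: SnCl4 (1.1 equiv), 2,6-di-tert-butyl-4-methylpyridine (0.3 equiv), CH2Cl2, −78 → −40 °C; sat aq NaHCO3; organic phase, DBU (0.2 equiv), CH2Cl2, 0 °C → rt
Reagents that add atoms: none
Why: SnCl4 pulls the allylic oxygen off the acetal carbon and the resulting E-oxocarbenium ion 15 (C5=O1) folds into a chair of C5, O1, C2, the carbinol carbon, C3 and C4, in which a 2-oxonia-Cope shift makes C4–C5 and breaks the C2–carbinol bond to give 16, whose tin enolate carbon C3 then attacks the new C2=O1 cation; Prins cyclisation followed by pinacol migration of C2 describes the same bond changes stepwise. The closest known reaction is the acetal-initiated Prins–pinacol synthesis of 3-acyl tetrahydrofurans from allylic diol acetals, which also accepts secondary carbinols that end as formyl groups. The one ring formed, the oxolane, closes by a 5-(enolexo)-endo-trig aldol addition (in the Prins reading by 6-endo-trig cyclisation and ring contraction). C5 is fixed by the E cation carrying its aryl group equatorial, C4 by the Z-alkene, which forces the benzyl group axial and so cis to the C5 aryl group, C2 by bond formation on the face that the carbinol carbon vacates, which keeps its aryl group equatorial and cis to that on C5, and the absolute sense by the two carbinol centres of 14, both of which choose the same chair because aryl and stannyloxy groups are equatorial and only the carbinol hydrogen faces the axial benzyl group. C3 arises cis to both neighbours (17) because C5 and C2 add to the same alkene face, and catalytic DBU then relaxes this single enolisable centre to the trans,trans aldehyde 18. The step needs ionisation at the acetal carbon rather than at the benzylic C2–O bond and one face of the alkene, which the doubly donor-stabilised acetal cation, the low temperature, the proton scavenger and the matched anti-diol should secure.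

Step 7
Reactants: 19 4-bromoresorcinol
Product: 20 2,4-bis(benzyloxy)-1-bromobenzene
Conditions: BnBr, K2CO3, DMF, rt → 50 °C
Reagents that add atoms: benzyl bromide, BrCc1ccccc1
Why: Williamson ether synthesis on both phenols.

Step 8
Reactants: 18 oxolane-3-carbaldehyde; 20 2,4-bis(benzyloxy)-1-bromobenzene
Product: 22 [2,4-bis(benzyloxy)phenyl]{tetrabenzyl oxolan-3-yl}methanol (ring centres as in 18, both carbinol epimers), via aryllithium 21 (not isolated)
Conditions: 20, n-BuLi, THF, −78 °C; 18, −78 °C; sat aq NH4Cl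
Reagents that add atoms: none
Why: Bromine–lithium exchange followed by 1,2-addition of the aryllithium to the aldehyde at −78 °C, which should outrun enolisation, the new carbinol centre being a mixture that the next step erases.

Step 9
Reactants: 22 secondary benzylic alcohol
Product: 23 [2,4-bis(benzyloxy)phenyl]{(2S,3S,4S,5R)-4-[4-(benzyloxy)benzyl]-2-[4-(benzyloxy)phenyl]-5-[2,4-bis(benzyloxy)phenyl]oxolan-3-yl}methanone
Conditions: Dess–Martin periodinane, NaHCO3, CH2Cl2, 0 °C → rt
Reagents that add atoms: none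
Why: Dess–Martin oxidation under buffered conditions gives the aryl ketone without touching the benzylic ethers, and C3 already holds the more stable trans,trans arrangement, so enolisation cannot harm it.

Step 10
Reactants: 23 hexabenzyl ketone
Product: 24 (2,4-dihydroxyphenyl){(2S,3S,4S,5R)-5-(2,4-dihydroxyphenyl)-4-(4-hydroxybenzyl)-2-(4-hydroxyphenyl)oxolan-3-yl}methanone (target)
Conditions: H2 (1 atm), 10% Pd/C, EtOAc–THF, rt, stopped at the calculated uptake
Reagents that add atoms: none
Why: Catalytic hydrogenolysis, in which the six aryl benzyl ethers should cleave well before the ring C2–O1 and C5–O1 bonds in a neutral aprotic solvent, as is usual for 2,5-diaryl tetrahydrofuran lignans, while the hydrogen-bonded 2-hydroxyaryl ketone resists reduction.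

Compound list
1 | 4-(benzyloxy)benzaldehyde | O=Cc1ccc(OCc2ccccc2)cc1 | starting material
2 | allenylboronic acid pinacol ester | C=C=CB1OC(C)(C)C(C)(C)O1 | starting material
3 | (E)-[3-(pinacolboryl)allyl]bis(isopinocampheyl)borane | CC1(C)OB(/C=C/CB([C@@H]2C[C@@H]3C[C@H]([C@H]2C)C3(C)C)[C@@H]2C[C@@H]3C[C@H]([C@H]2C)C3(C)C)OC1(C)C | intermediate
4 | bis(isopinocampheyl)borinate of the anti 1-aryl-2-(pinacolboryl)but-3-en-1-ol | O([C@H](c1ccc(OCc2ccccc2)cc1)[C@@H](B1OC(C)(C)C(C)(C)O1)C=C)B([C@@H]1C[C@@H]2C[C@H]([C@H]1C)C2(C)C)[C@@H]1C[C@@H]2C[C@H]([C@H]1C)C2(C)C | intermediate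
5 | (1R,2S)-1-[4-(benzyloxy)phenyl]but-3-ene-1,2-diol | O[C@H](c1ccc(OCc2ccccc2)cc1)[C@@H](O)C=C | intermediate
6 | 2,4-bis(benzyloxy)benzaldehyde | O=Cc1ccc(OCc2ccccc2)cc1OCc1ccccc1 | starting material
7 | 2,4-bis(benzyloxy)benzaldehyde dimethyl acetal | COC(OC)c1ccc(OCc2ccccc2)cc1OCc1ccccc1 | intermediate
8 | (4R,5S)-4-[4-(benzyloxy)phenyl]-2-[2,4-bis(benzyloxy)phenyl]-5-ethenyl-1,3-dioxolane | C1(c2ccc(OCc3ccccc3)cc2OCc2ccccc2)O[C@H](c2ccc(OCc3ccccc3)cc2)[C@H](C=C)O1 | intermediate
9 | 1-(cis-dioxolan-4-yl)ethane-1,2-diol from osmylation of 8 (both carbinol epimers) | C1(c2ccc(OCc3ccccc3)cc2OCc2ccccc2)O[C@H](c2ccc(OCc3ccccc3)cc2)[C@H](C(O)CO)O1 | intermediate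
10 | (4R,5R)-5-[4-(benzyloxy)phenyl]-2-[2,4-bis(benzyloxy)phenyl]-1,3-dioxolane-4-carbaldehyde | C1(c2ccc(OCc3ccccc3)cc2OCc2ccccc2)O[C@H](c2ccc(OCc3ccccc3)cc2)[C@H](C=O)O1 | intermediate
11 | 1-(benzyloxy)-4-(2-bromoethyl)benzene | BrCCc1ccc(OCc2ccccc2)cc1 | starting material
12 | {2-[4-(benzyloxy)phenyl]ethyl}triphenylphosphonium bromide | [Br-].c1ccccc1[P+](CCc1ccc(OCc2ccccc2)cc1)(c1ccccc1)c1ccccc1 | intermediate
13 | {2-[4-(benzyloxy)phenyl]ethylidene}triphenylphosphorane | c1ccccc1P(=CCc1ccc(OCc2ccccc2)cc1)(c1ccccc1)c1ccccc1 | intermediate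
14 | (4R,5S)-4-[4-(benzyloxy)phenyl]-5-{(1Z)-3-[4-(benzyloxy)phenyl]prop-1-enyl}-2-[2,4-bis(benzyloxy)phenyl]-1,3-dioxolane | C1(c2ccc(OCc3ccccc3)cc2OCc2ccccc2)O[C@H](c2ccc(OCc3ccccc3)cc2)[C@H](/C=C\Cc2ccc(OCc3ccccc3)cc2)O1 | intermediate
15 | E-oxocarbenium chloride (C5=O1) carrying the trichlorostannyl alkoxide on the carbinol carbon | C(c1ccccc1)Oc1cc(OCc2ccccc2)ccc1/C=[O+]/[C@H](c1ccc(OCc2ccccc2)cc1)[C@H](/C=C\Cc1ccc(OCc2ccccc2)cc1)O[Sn](Cl)(Cl)Cl.[Cl-] | intermediate
16 | E-oxocarbenium chloride (C2=O1) carrying the E trichlorostannyl enolate (C3), C4 and C5 set | C(c1ccccc1)Oc1ccc(cc1)/C=[O+]/[C@@H](c1ccc(OCc2ccccc2)cc1OCc1ccccc1)[C@@H](Cc1ccc(OCc2ccccc2)cc1)/C=C/O[Sn](Cl)(Cl)Cl.[Cl-] | intermediate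
17 | (2S,3R,4S,5R) all-cis oxolane-3-carbaldehyde, tetrabenzyl ether | O=C[C@@H]1[C@H](Cc2ccc(OCc3ccccc3)cc2)[C@H](c2ccc(OCc3ccccc3)cc2OCc2ccccc2)O[C@@H]1c1ccc(OCc2ccccc2)cc1 | intermediate
18 | (2S,3S,4S,5R)-4-[4-(benzyloxy)benzyl]-2-[4-(benzyloxy)phenyl]-5-[2,4-bis(benzyloxy)phenyl]oxolane-3-carbaldehyde | O=C[C@H]1[C@H](Cc2ccc(OCc3ccccc3)cc2)[C@H](c2ccc(OCc3ccccc3)cc2OCc2ccccc2)O[C@@H]1c1ccc(OCc2ccccc2)cc1 | intermediate
19 | 4-bromoresorcinol | Oc1ccc(Br)c(O)c1 | starting material
20 | 2,4-bis(benzyloxy)-1-bromobenzene | Brc1ccc(OCc2ccccc2)cc1OCc1ccccc1 | intermediate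
21 | 2,4-bis(benzyloxy)phenyllithium | [Li]c1ccc(OCc2ccccc2)cc1OCc1ccccc1 | intermediate
22 | hexabenzyl carbinol, ring centres as in 18, both carbinol epimers | OC(c1ccc(OCc2ccccc2)cc1OCc1ccccc1)[C@H]1[C@H](Cc2ccc(OCc3ccccc3)cc2)[C@H](c2ccc(OCc3ccccc3)cc2OCc2ccccc2)O[C@@H]1c1ccc(OCc2ccccc2)cc1 | intermediate
23 | hexabenzyl ketone, (2S,3S,4S,5R) | O=C(c1ccc(OCc2ccccc2)cc1OCc1ccccc1)[C@H]1[C@H](Cc2ccc(OCc3ccccc3)cc2)[C@H](c2ccc(OCc3ccccc3)cc2OCc2ccccc2)O[C@@H]1c1ccc(OCc2ccccc2)cc1 | intermediate
24 | (2,4-dihydroxyphenyl){(2S,3S,4S,5R)-5-(2,4-dihydroxyphenyl)-4-(4-hydroxybenzyl)-2-(4-hydroxyphenyl)oxolan-3-yl}methanone | O=C(c1ccc(O)cc1O)[C@H]1[C@H](Cc2ccc(O)cc2)[C@H](c2ccc(O)cc2O)O[C@@H]1c1ccc(O)cc1 | target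

Total step count: 10. Longest linear sequence: 8 (steps 1, 2, 3, 5, 6, 8, 9, 10).

Steps most likely to fail

**Step 6.** The doubly donor-stabilised cation may react too slowly with the unactivated alkene. Several processes could then overtake ring closure:
- ionisation of the benzylic C2–O or C5–O bonds;
- loss of 4-(benzyloxy)benzaldehyde from the oxonia-Cope intermediate;
- a 1,2-hydride shift from the axial carbinol C–H bond towards a pyran-3-one.

Prolonged contact with the Lewis acid could also epimerise C5 and erase the cis C4/C5 relation.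

The fallback changes the precursor. It sets out from 10 and comes back at 18. Aldehyde 10 is equilibrated with DBU in CH2Cl2 to the more stable (4S,5R)-trans-dioxolane-4-carbaldehyde F1. Ylide 13 converts this, now free of any epimerisation risk, into the (4R,5R)-trans-4-aryl-5-(Z-alkenyl)dioxolane F2, the acetal of the syn diol. This is then treated with SnCl4 and DBU as in step 6. In its chair the carbinol hydrogen is equatorial and cannot migrate, and the unstrained trans-dioxolane should be less prone to stray ionisation. The price is an axial stannyloxy group beside the axial benzyl group, so the facial bias rests on the equatorial C2 aryl group alone.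

**Step 5.** Base-induced epimerisation of the cis aldehyde centre towards the trans series, β-elimination of the ring oxygen and erosion of Z-selectivity are the processes to fear.

The fallback avoids an α-oxy aldehyde altogether. It sets out from 8 and comes back at 14, skipping steps 3 to 5. It is a Z-selective cross-metathesis of the vinyl dioxolane 8 with an excess of purchased 1-allyl-4-(benzyloxy)benzene. The catalyst is the cyclometalated nitrato ruthenium Z-selective Grubbs catalyst (adamantyl-chelated carbene with an N-2,6-diisopropylphenyl group), in THF at 35 °C under a slow argon purge. No new compound is made (F0).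

**Step 10.** Hydrogenolytic opening of the benzylic C2–O1 or C5–O1 bonds may occur. Epimerisation at C5 through quinone-methide-type ionisation is also possible once the ortho and para phenols are free on the metal surface.

The fallback separates benzyl removal from phenol release. It sets out from 23 and comes back at 24. PdCl2 (cat), Et3SiH and Et3N in CH2Cl2 exchange every benzyl group for a silyl group in a basic, hydrogen-gas-free medium. This gives the hexakis(triethylsilyl) ether F3. It is then desilylated without metal by Bu4NF buffered with AcOH in THF at 0 °C.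

Further compounds
F1 | step 6 | (4S,5R)-5-[4-(benzyloxy)phenyl]-2-[2,4-bis(benzyloxy)phenyl]-1,3-dioxolane-4-carbaldehyde (4,5-trans) | C1(c2ccc(OCc3ccccc3)cc2OCc2ccccc2)O[C@H](c2ccc(OCc3ccccc3)cc2)[C@@H](C=O)O1
F2 | step 6 | (4R,5R)-4-[4-(benzyloxy)phenyl]-5-{(1Z)-3-[4-(benzyloxy)phenyl]prop-1-enyl}-2-[2,4-bis(benzyloxy)phenyl]-1,3-dioxolane (4,5-trans) | C1(c2ccc(OCc3ccccc3)cc2OCc2ccccc2)O[C@H](c2ccc(OCc3ccccc3)cc2)[C@@H](/C=C\Cc2ccc(OCc3ccccc3)cc2)O1
F0 | step 5 | none | none
F3 | step 10 | hexakis(triethylsilyl) ether of 24 | O=C(c1ccc(O[Si](CC)(CC)CC)cc1O[Si](CC)(CC)CC)[C@H]1[C@H](Cc2ccc(O[Si](CC)(CC)CC)cc2)[C@H](c2ccc(O[Si](CC)(CC)CC)cc2O[Si](CC)(CC)CC)O[C@@H]1c1ccc(O[Si](CC)(CC)CC)cc1
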